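## Retrosynthetic overview

1. The C5–OH is installed last, on the finished skeleton, by sterically controlled iridium-catalysed C–H borylation/oxidation, so no phenol protecting group is carried.
2. The lactone C–O bond and the C3 stereocentre come from one redox-neutral key step: rhodium/Duanphos-catalysed enantioselective intramolecular ketone hydroacylation of a 2-acyl-6-methoxybenzaldehyde.
3. The keto aldehyde comes from a single Grignard addition of a C9 alkenyl chain to 4-methoxyphthalide, then alcohol oxidation. The bought lactone is transposed: its C=O carbon becomes C3 and its CH2 becomes the new lactone carbonyl.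
4. The remote C10′ ketone and C13′ carbinol come from cross-metathesis plus C=C hydrogenation with a vinyl ketone made from (S)-γ-valerolactone (chiral pool).
5. Ring order: benzene ring A is bought; the bought lactone is opened in step 1; lactone ring B of the target is the only ring formed (step 8).

Assumption: 4-methoxyphthalide, 9-bromonon-1-ene and (S)-γ-valerolactone are taken as catalog compounds; the target is made as the open-chain γ-hydroxy ketone drawn.

## Route

Step 1
Reactants: 1 4-methoxy-2-benzofuran-1(3H)-one (4-methoxyphthalide); 2 9-bromonon-1-ene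
Product: 4 1-[2-(hydroxymethyl)-3-methoxyphenyl]dec-9-en-1-one (ring–chain tautomer of its cyclic hemiketal), via non-8-enylmagnesium bromide 3 (not isolated)
Conditions: 2, Mg, THF, 40 °C; then 1, THF, −78 → −40 °C; aq. NH4Cl
Reagents that add atoms: none
Why: Grignard formation followed by nucleophilic addition to the lactone carbonyl; the tetrahedral bromomagnesium hemiketalate is stable at low temperature, so only one addition occurs, and no stereocentre is formed.

Step 2
Reactants: 4 1-[2-(hydroxymethyl)-3-methoxyphenyl]dec-9-en-1-one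
Product: 5 2-(dec-9-enoyl)-6-methoxybenzaldehyde
Conditions: Dess–Martin periodinane, CH2Cl2, 0 °C → rt
Reagents that add atoms: none
Why: Dess–Martin oxidation; the hemiketal tautomer has no carbinol hydrogen, so only the benzylic primary alcohol of the open form can be oxidised and the equilibrium drains to the keto aldehyde.

Step 3
Reactants: 6 (5S)-5-methyloxolan-2-one ((S)-γ-valerolactone)
Product: 7 (4S)-4-hydroxy-N-methoxy-N-methylpentanamide
Conditions: MeNH(OMe)·HCl, AlMe3, CH2Cl2, 0 °C → rt; cold dilute aq. HCl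
Reagents that add atoms: N,O-dimethylhydroxylamine hydrochloride, CNOC.Cl
Why: Weinreb aminolysis of a lactone by the aluminium amide made in the flask; the (S) carbinol centre comes from the chiral pool and is not touched.

Step 4
Reactants: 7 (4S)-4-hydroxy-N-methoxy-N-methylpentanamide
Product: 8 (4S)-4-[(tert-butyldimethylsilyl)oxy]-N-methoxy-N-methylpentanamide
Conditions: TBSCl, imidazole, DMF, rt
Reagents that add atoms: tert-butyldimethylsilyl chloride, CC(C)(C)[Si](C)(C)Cl
Why: standard silylation of a secondary alcohol, which also blocks relactonisation of the γ-hydroxy amide.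

Step 5
Reactants: 8 (4S)-4-[(tert-butyldimethylsilyl)oxy]-N-methoxy-N-methylpentanamide
Product: 9 (6S)-6-[(tert-butyldimethylsilyl)oxy]hept-1-en-3-one
Conditions: CH2=CHMgBr, THF, 0 °C; inverse quench into cold 1 M HCl
Reagents that add atoms: vinylmagnesium bromide, C=C[Mg]Br
Why: Weinreb ketone synthesis; the chelated tetrahedral intermediate prevents over-addition, and the acidic inverse quench keeps the liberated amine from adding to the enone.

Step 6
Reactants: 5 2-(dec-9-enoyl)-6-methoxybenzaldehyde; 9 (6S)-6-[(tert-butyldimethylsilyl)oxy]hept-1-en-3-one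
Product: 10 2-[(9E,14S)-14-[(tert-butyldimethylsilyl)oxy]-11-oxopentadec-9-enoyl]-6-methoxybenzaldehyde
Conditions: 9 (2 equiv), RuCl2(H2IMes)(PCy3)(=CHPh) (second-generation Grubbs catalyst, 5 mol %), CH2Cl2, 40 °C
Reagents that add atoms: none
Why: olefin cross-metathesis of a terminal alkene with an electron-poor vinyl ketone that does not homodimerise, giving the E-enone; aldehyde, ketones and silyl ether are tolerated.

Step 7
Reactants: 10 2-[(9E,14S)-14-[(tert-butyldimethylsilyl)oxy]-11-oxopentadec-9-enoyl]-6-methoxybenzaldehyde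
Product: 11 2-[(14S)-14-[(tert-butyldimethylsilyl)oxy]-11-oxopentadecanoyl]-6-methoxybenzaldehyde
Conditions: H2 (1 atm), 10% Pd/C, Ph2S (1 mol %), EtOAc, rt
Reagents that add atoms: none
Why: chemoselective heterogeneous hydrogenation; sulfide-poisoned Pd/C saturates the conjugated C=C but leaves the aryl aldehyde and aryl ketone alone.

Step 8
Reactants: 11 2-[(14S)-14-[(tert-butyldimethylsilyl)oxy]-11-oxopentadecanoyl]-6-methoxybenzaldehyde
Product: 12 (3S)-3-[(13S)-13-[(tert-butyldimethylsilyl)oxy]-10-oxotetradecyl]-7-methoxy-2-benzofuran-1(3H)-one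
Conditions: [Rh(cod)Cl]2 (2.5 mol %), (S,S′,R,R′)-Duanphos (5.5 mol %), AgNO3 (5 mol %), degassed toluene, 90 °C
Reagents that add atoms: none
Why: rhodium-catalysed enantioselective intramolecular ketone hydroacylation; the aldehyde C–H adds to cationic monovalent rhodium, the ortho ketone C=O inserts into Rh–H on one face inside the chiral bisphosphine pocket, and C–O reductive elimination closes the lactone and sets C3 as (S) (this ligand antipode is the one that gives (S)-3-alkylphthalides; its mirror image is used if the assay shows the opposite sense), while the nitrate counterion suppresses decarbonylation and the remote dialkyl ketone cannot reach the metal.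

Step 9
Reactants: 12 (3S)-3-[(13S)-13-[(tert-butyldimethylsilyl)oxy]-10-oxotetradecyl]-7-methoxy-2-benzofuran-1(3H)-one
Product: 14 (3S)-3-[(13S)-13-[(tert-butyldimethylsilyl)oxy]-10-oxotetradecyl]-5-hydroxy-7-methoxy-2-benzofuran-1(3H)-one, via C5 pinacol boronate 13 (not isolated)
Conditions: [Ir(cod)OMe]2 (1.5 mol %), 4,4′-di-tert-butyl-2,2′-bipyridine (3 mol %), B2pin2 (0.7 equiv), THF, 80 °C; evaporate; then Oxone (2KHSO5·KHSO4·K2SO4), acetone/H2O, rt, 10 min
Reagents that add atoms: bis(pinacolato)diboron, CC1(C)OB(OC1(C)C)B1OC(C)(C)C(C)(C)O1 (boron of 13); potassium peroxymonosulfate KHSO5, [K+].[O-]S(=O)(=O)OO (phenol oxygen of 14)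
Why: sterically controlled iridium-catalysed aromatic C–H borylation followed by C–B oxidation; C5–H is the only ring hydrogen with no ortho substituent (C4–H flanks C3, C6–H flanks OMe), the lactone carbonyl has no free ortho position to direct to, and neither stereocentre is touched.

Step 10
Reactants: 14 (3S)-3-[(13S)-13-[(tert-butyldimethylsilyl)oxy]-10-oxotetradecyl]-5-hydroxy-7-methoxy-2-benzofuran-1(3H)-one
Product: 15 (3S)-5-hydroxy-3-[(13S)-13-hydroxy-10-oxotetradecyl]-7-methoxy-2-benzofuran-1(3H)-one (target)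
Conditions: HF·pyridine, THF/pyridine, 0 °C → rt
Reagents that add atoms: none
Why: fluoride-mediated desilylation under mild, weakly acidic conditions that neither open the lactone nor epimerise C3.

## Compound list

1 | 4-methoxy-2-benzofuran-1(3H)-one (4-methoxyphthalide) | COc1cccc2c1COC2=O | starting material
2 | 9-bromonon-1-ene | C=CCCCCCCCBr | starting material
3 | non-8-enylmagnesium bromide | C=CCCCCCCC[Mg]Br | intermediate
4 | 1-[2-(hydroxymethyl)-3-methoxyphenyl]dec-9-en-1-one | COc1cccc(C(=O)CCCCCCCC=C)c1CO | intermediate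
5 | 2-(dec-9-enoyl)-6-methoxybenzaldehyde | COc1cccc(C(=O)CCCCCCCC=C)c1C=O | intermediate
6 | (5S)-5-methyloxolan-2-one ((S)-γ-valerolactone) | C[C@H]1CCC(=O)O1 | starting material
7 | (4S)-4-hydroxy-N-methoxy-N-methylpentanamide | C[C@H](O)CCC(=O)N(C)OC | intermediate
8 | (4S)-4-[(tert-butyldimethylsilyl)oxy]-N-methoxy-N-methylpentanamide | C[C@H](O[Si](C)(C)C(C)(C)C)CCC(=O)N(C)OC | intermediate
9 | (6S)-6-[(tert-butyldimethylsilyl)oxy]hept-1-en-3-one | C[C@H](O[Si](C)(C)C(C)(C)C)CCC(=O)C=C | intermediate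
10 | 2-[(9E,14S)-14-[(tert-butyldimethylsilyl)oxy]-11-oxopentadec-9-enoyl]-6-methoxybenzaldehyde | COc1cccc(C(=O)CCCCCCC/C=C/C(=O)CC[C@H](C)O[Si](C)(C)C(C)(C)C)c1C=O | intermediate
11 | 2-[(14S)-14-[(tert-butyldimethylsilyl)oxy]-11-oxopentadecanoyl]-6-methoxybenzaldehyde | COc1cccc(C(=O)CCCCCCCCCC(=O)CC[C@H](C)O[Si](C)(C)C(C)(C)C)c1C=O | intermediate
12 | (3S)-3-[(13S)-13-[(tert-butyldimethylsilyl)oxy]-10-oxotetradecyl]-7-methoxy-2-benzofuran-1(3H)-one | COc1cccc2c1C(=O)O[C@H]2CCCCCCCCCC(=O)CC[C@H](C)O[Si](C)(C)C(C)(C)C | intermediate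
13 | (3S)-3-[(13S)-13-[(tert-butyldimethylsilyl)oxy]-10-oxotetradecyl]-7-methoxy-5-(4,4,5,5-tetramethyl-1,3,2-dioxaborolan-2-yl)-2-benzofuran-1(3H)-one | COc1cc(B3OC(C)(C)C(C)(C)O3)cc2c1C(=O)O[C@H]2CCCCCCCCCC(=O)CC[C@H](C)O[Si](C)(C)C(C)(C)C | intermediate
14 | (3S)-3-[(13S)-13-[(tert-butyldimethylsilyl)oxy]-10-oxotetradecyl]-5-hydroxy-7-methoxy-2-benzofuran-1(3H)-one | COc1cc(O)cc2c1C(=O)O[C@H]2CCCCCCCCCC(=O)CC[C@H](C)O[Si](C)(C)C(C)(C)C | intermediate
15 | (3S)-5-hydroxy-3-[(13S)-13-hydroxy-10-oxotetradecyl]-7-methoxy-2-benzofuran-1(3H)-one | COc1cc(O)cc2c1C(=O)O[C@H]2CCCCCCCCCC(=O)CC[C@H](C)O | target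

## Step count and risks

Total steps: 10. Longest linear sequence: 8 (steps 3, 4, 5, 6, 7, 8, 9, 10, from (S)-γ-valerolactone); the aryl branch is 7 steps.

**Step 8 (hydroacylation).** The aldehyde is flanked by OMe and the acyl group, so C–H insertion may be slow and decarbonylation or low ee could result. The fallback sets out from 11 and comes back at 12. Pinnick oxidation (NaClO2, NaH2PO4, 2-methylbut-2-ene, t-BuOH/H2O) gives 2-[(14S)-14-[(tert-butyldimethylsilyl)oxy]-11-oxopentadecanoyl]-6-methoxybenzoic acid F1. Methylation with MeI and K2CO3 in DMF gives methyl 2-[(14S)-14-[(tert-butyldimethylsilyl)oxy]-11-oxopentadecanoyl]-6-methoxybenzoate F2. Noyori asymmetric transfer hydrogenation with RuCl(p-cymene)[(S,S)-TsDPEN] in HCO2H/Et3N reduces only the aryl ketone and gives methyl 2-[(1S,14S)-14-[(tert-butyldimethylsilyl)oxy]-1-hydroxy-11-oxopentadecyl]-6-methoxybenzoate F3, which lactonises (cat. p-TsOH if not spontaneous) to 12.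

**Step 9 (late C–H borylation/oxidation).** The pinacolborane formed in the flask could reduce the dialkyl ketone. The fallback sets out from 12 and comes back at 15. 1,2-Bis(trimethylsilyloxy)ethane with catalytic TMSOTf in CH2Cl2 at −78 °C masks the ketone as (3S)-3-{9-[2-((3S)-3-[(tert-butyldimethylsilyl)oxy]butyl)-1,3-dioxolan-2-yl]nonyl}-7-methoxy-2-benzofuran-1(3H)-one F4. The same iridium borylation then gives (3S)-3-{9-[2-((3S)-3-[(tert-butyldimethylsilyl)oxy]butyl)-1,3-dioxolan-2-yl]nonyl}-7-methoxy-5-(4,4,5,5-tetramethyl-1,3,2-dioxaborolan-2-yl)-2-benzofuran-1(3H)-one F5, and Oxone gives (3S)-3-{9-[2-((3S)-3-[(tert-butyldimethylsilyl)oxy]butyl)-1,3-dioxolan-2-yl]nonyl}-5-hydroxy-7-methoxy-2-benzofuran-1(3H)-one F6. Aqueous 1 M HCl in THF removes the dioxolane and the silyl ether together and gives 15.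

**Step 7 (C=C hydrogenation beside a free aryl aldehyde).** The aldehyde could be reduced. The fallback sets out from 4 (with 9) and comes back at 11; it runs the chain extension at the alcohol oxidation level, where no aldehyde exists. Cross-metathesis of 4 with 9 under the step 6 conditions gives (9E,14S)-14-[(tert-butyldimethylsilyl)oxy]-1-[2-(hydroxymethyl)-3-methoxyphenyl]pentadec-9-ene-1,11-dione F7. Hydrogenation (H2, Pd/C, Ph2S, EtOAc) gives (14S)-14-[(tert-butyldimethylsilyl)oxy]-1-[2-(hydroxymethyl)-3-methoxyphenyl]pentadecane-1,11-dione F8, and Dess–Martin oxidation then gives 11.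

## Further compounds

F1 | step 8 | 2-[(14S)-14-[(tert-butyldimethylsilyl)oxy]-11-oxopentadecanoyl]-6-methoxybenzoic acid | COc1cccc(C(=O)CCCCCCCCCC(=O)CC[C@H](C)O[Si](C)(C)C(C)(C)C)c1C(=O)O
F2 | step 8 | methyl 2-[(14S)-14-[(tert-butyldimethylsilyl)oxy]-11-oxopentadecanoyl]-6-methoxybenzoate | COc1cccc(C(=O)CCCCCCCCCC(=O)CC[C@H](C)O[Si](C)(C)C(C)(C)C)c1C(=O)OC
F3 | step 8 | methyl 2-[(1S,14S)-14-[(tert-butyldimethylsilyl)oxy]-1-hydroxy-11-oxopentadecyl]-6-methoxybenzoate | COC(=O)c1c(OC)cccc1[C@@H](O)CCCCCCCCCC(=O)CC[C@H](C)O[Si](C)(C)C(C)(C)C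
F4 | step 9 | (3S)-3-{9-[2-((3S)-3-[(tert-butyldimethylsilyl)oxy]butyl)-1,3-dioxolan-2-yl]nonyl}-7-methoxy-2-benzofuran-1(3H)-one | COc1cccc2c1C(=O)O[C@H]2CCCCCCCCCC3(CC[C@H](C)O[Si](C)(C)C(C)(C)C)OCCO3
F5 | step 9 | (3S)-3-{9-[2-((3S)-3-[(tert-butyldimethylsilyl)oxy]butyl)-1,3-dioxolan-2-yl]nonyl}-7-methoxy-5-(4,4,5,5-tetramethyl-1,3,2-dioxaborolan-2-yl)-2-benzofuran-1(3H)-one | COc1cc(B4OC(C)(C)C(C)(C)O4)cc2c1C(=O)O[C@H]2CCCCCCCCCC3(CC[C@H](C)O[Si](C)(C)C(C)(C)C)OCCO3
F6 | step 9 | (3S)-3-{9-[2-((3S)-3-[(tert-butyldimethylsilyl)oxy]butyl)-1,3-dioxolan-2-yl]nonyl}-5-hydroxy-7-methoxy-2-benzofuran-1(3H)-one | COc1cc(O)cc2c1C(=O)O[C@H]2CCCCCCCCCC3(CC[C@H](C)O[Si](C)(C)C(C)(C)C)OCCO3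
F7 | step 7 | (9E,14S)-14-[(tert-butyldimethylsilyl)oxy]-1-[2-(hydroxymethyl)-3-methoxyphenyl]pentadec-9-ene-1,11-dione | COc1cccc(C(=O)CCCCCCC/C=C/C(=O)CC[C@H](C)O[Si](C)(C)C(C)(C)C)c1CO
F8 | step 7 | (14S)-14-[(tert-butyldimethylsilyl)oxy]-1-[2-(hydroxymethyl)-3-methoxyphenyl]pentadecane-1,11-dione | COc1cccc(C(=O)CCCCCCCCCC(=O)CC[C@H](C)O[Si](C)(C)C(C)(C)C)c1CO
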